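The carbocycle of the target is a cyclohexa-2,4-dienone fused to a 2,2-dimethyl-2H-pyran; in chromene numbering the fusion carbon C4a is quaternary and is the only stereocentre. It bears a prenyl group and the vinyl carbon C4, and every ring oxygen (O1 at C8a, the C5 carbonyl, the C7 hydroxyl) is ortho or para to it, so C4a is the natural nucleophile of the parent arene. Cleaving C4–C4a gives an achiral, mirror-symmetric 1,1-dimethylpropargyl ether of deoxycohumulone, isomeric with the target. One enantioselective gold-catalysed 6-endo-dig attack of a prenyl-bearing ortho carbon on the alkyne should then build the pyran, break aromaticity and set C4a.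

Key step: step 5

Assumption: the target is one enol tautomer of a rapidly equilibrating cyclic β-triketone, so its tautomers count as one compound; DTBM-SEGPHOS (5,5'-bis[bis(3,5-di-tert-butyl-4-methoxyphenyl)phosphino]-4,4'-bi-1,3-benzodioxole) is used as the antipode that delivers (R) at C4a, to be identified in a trial run.

## Route

Step 1
Reactants: 1 phloroglucinol (benzene-1,3,5-triol); 2 isobutyryl chloride (2-methylpropanoyl chloride)
Product: 3 phlorisobutyrophenone (2-methyl-1-(2,4,6-trihydroxyphenyl)propan-1-one)
Conditions: AlCl3 (4 equiv), PhNO2, 0 °C to 65 °C; then ice, 1 M HCl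
Reagents that add atoms: none
Why: Friedel–Crafts C-acylation of the very electron-rich triol should stop after one acyl group, because the aryl ketone, chelated to aluminium, deactivates the ring towards a second acylation.

Step 2
Reactants: 3 phlorisobutyrophenone; 4 prenyl bromide (1-bromo-3-methylbut-2-ene)
Product: 6 deoxycohumulone, via 3-prenylphlorisobutyrophenone 5 (not isolated)
Conditions: 4 (2.1 equiv), 10% aq. KOH, 0 °C, argon; then 2 M HCl
Reagents that add atoms: none
Why: Twofold C-alkylation of the ambident phenolate by the allylic bromide (SN2), favoured over O-alkylation in water where the oxygens are hydrogen-bonded, should fill both free ring carbons, while the limited amount of bromide, the low temperature and the exclusion of air hold back geminal prenylation and oxidation of the product.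

Step 3
Reactants: 7 2-methylbut-3-yn-2-ol
Product: 8 3-chloro-3-methylbut-1-yne
Conditions: conc. HCl, CaCl2, CuCl (cat.), Cu powder (cat.), 0 °C to rt; distillation
Reagents that add atoms: hydrogen chloride, Cl
Why: Copper-assisted SN1 substitution of the tertiary propargylic alcohol by chloride through the stabilised propargylic cation should give the volatile chloride, which CaCl2 salts out of the acid layer before distillation.

Step 4
Reactants: 6 deoxycohumulone; 8 3-chloro-3-methylbut-1-yne
Product: 9 1-[2,6-dihydroxy-4-(2-methylbut-3-yn-2-yloxy)-3,5-bis(3-methylbut-2-enyl)phenyl]-2-methylpropan-1-one (achiral propargyl ether)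
Conditions: 8 (1.2 equiv), CuCl2·2H2O (1 mol %), DBU (1.05 equiv), MeCN, −5 °C to 0 °C, argon
Reagents that add atoms: none
Why: Copper-catalysed O-propargylation of a phenol by a tertiary propargylic chloride (through a copper acetylide/allenylidene that accepts the phenoxide at its tertiary carbon) should etherify only the hydroxyl para to the acyl group, since one equivalent of DBU ionises this most acidic, non-chelated hydroxyl and attack through carbon would have to join two fully substituted carbons.

Step 5
Reactants: 9 achiral propargyl ether
Product: 10 (4aR)-7-hydroxy-2,2-dimethyl-4a,8-bis(3-methylbut-2-enyl)-6-(2-methylpropanoyl)-2H-chromen-5(4aH)-one (target)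
Conditions: DTBM-SEGPHOS(AuCl)2 (5 mol %; the antipode that gives (4aR)-10), AgNTf2 (10 mol %), 4 Å MS, CH2Cl2/toluene, −40 °C to −10 °C, argon, dark
Reagents that add atoms: none
Why: Proposed new method: the cationic monovalent gold complex binds the terminal alkyne of 9, and the prenyl-bearing ortho carbon (future C4a), the most electron-rich ring position because all three ring oxygens are ortho or para to it, adds to the terminal alkyne carbon (future C4) anti to the metal; the arenium ion cannot rearomatise because C4a has no hydrogen, so it loses the proton of the adjacent C5 hydroxyl to become the cyclohexa-2,4-dienone, and this proton then cleaves the vinyl–gold bond and leaves the cis C3=C4 alkene. The closest known reaction types are the gold-catalysed 6-endo-dig hydroarylation of aryl 1,1-dimethylpropargyl ethers to 2,2-dimethyl-2H-chromenes and the catalytic asymmetric dearomatisation of phenols and naphthols by tethered metal-activated alkynes. The one ring closed is the 2H-pyran (O1, C2, C3, C4, C4a, C8a) in a 6-endo-dig mode, and because the O1–C8a bond is never broken the pyran oxygen is the one etherified in step 4. The new stereocentre C4a (R) is set by the catalyst: the two faces of each ortho carbon of 9 are enantiotopic, and the axially chiral bisphosphine around the gold-bound alkyne decides which of them attacks. The step needs this enantiotopic-face selection together with chemoselectivity for the arene over the two prenyl alkenes and the two hydroxyls; the flanking prenyl groups turn the O–CMe2 bond out of the ring plane so that the alkyne sits over an ortho carbon, the geminal methyl groups favour the six-membered closure, the hydroxyls could reach the alkyne only through larger rings, and the alkyne is activated far more readily than the trisubstituted alkenes. The low temperature and the weakly coordinating NTf2 counterion are meant to suppress ionisation of the tertiary aryl ether and the propargyl Claisen pathway.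

## Compound list

1 | phloroglucinol (benzene-1,3,5-triol) | Oc1cc(O)cc(O)c1 | starting material
2 | isobutyryl chloride (2-methylpropanoyl chloride) | CC(C)C(=O)Cl | starting material
3 | phlorisobutyrophenone, 2-methyl-1-(2,4,6-trihydroxyphenyl)propan-1-one | CC(C)C(=O)c1c(O)cc(O)cc1O | intermediate
4 | prenyl bromide (1-bromo-3-methylbut-2-ene) | CC(C)=CCBr | starting material
5 | 3-prenylphlorisobutyrophenone, 2-methyl-1-[2,4,6-trihydroxy-3-(3-methylbut-2-enyl)phenyl]propan-1-one, formed and consumed in step 2 | CC(C)=CCc1c(O)cc(O)c(C(=O)C(C)C)c1O | intermediate
6 | deoxycohumulone, 2-methyl-1-[2,4,6-trihydroxy-3,5-bis(3-methylbut-2-enyl)phenyl]propan-1-one | CC(C)=CCc1c(O)c(CC=C(C)C)c(O)c(C(=O)C(C)C)c1O | intermediate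
7 | 2-methylbut-3-yn-2-ol | CC(C)(O)C#C | starting material
8 | 3-chloro-3-methylbut-1-yne | CC(C)(Cl)C#C | intermediate
9 | 1-[2,6-dihydroxy-4-(2-methylbut-3-yn-2-yloxy)-3,5-bis(3-methylbut-2-enyl)phenyl]-2-methylpropan-1-one, achiral | CC(C)=CCc1c(O)c(C(=O)C(C)C)c(O)c(CC=C(C)C)c1OC(C)(C)C#C | intermediate
10 | (4aR)-7-hydroxy-2,2-dimethyl-4a,8-bis(3-methylbut-2-enyl)-6-(2-methylpropanoyl)-2H-chromen-5(4aH)-one | CC(C)=CCC1=C2OC(C)(C)C=C[C@@]2(CC=C(C)C)C(=O)C(C(=O)C(C)C)=C1O | target

## Step count and risks

Total steps: 5. Longest linear sequence: 4 steps (1 → 3 → 6 → 9 → 10); step 3 is a one-step side branch.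

Steps most likely to fail:

1. Step 5 (the proposed new method). The catalyst may discriminate poorly between the two enantiotopic faces of each ortho carbon. The cationic metal may ionise the tertiary aryl ether, or the reaction may divert into a sigmatropic shift followed by unselective reclosure. Fallback by known chemistry, setting out from 9 and returning at 10:
   - Heating 9 in degassed o-xylene at about 130 °C should bring about the aromatic propargyl Claisen rearrangement. Since both ortho carbons are substituted, the shift has to stop at the racemic 3,5-dihydroxy-4,6-bis(3-methylbut-2-enyl)-6-(3-methylbuta-1,2-dienyl)-2-(2-methylpropanoyl)cyclohexa-2,4-dien-1-one F1.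
   - Achiral Ph3PAuCl/AgBF4 in toluene at room temperature (metal-catalysed hydroalkoxylation of a β-hydroxy allene) should then add the free enol hydroxyl on the former ether carbon to the dimethyl-substituted allene terminus. This gives racemic 7-hydroxy-2,2-dimethyl-4a,8-bis(3-methylbut-2-enyl)-6-(2-methylpropanoyl)-2H-chromen-5(4aH)-one F2.
   - Preparative HPLC on a cellulose tris(3,5-dimethylphenylcarbamate) phase should then deliver 10.
   - The site of ring closure would have to be confirmed, and any isomer closed through the C5 oxygen removed by chromatography.

2. Step 4. Alkylation may occur at carbon with dearomatisation, at a chelated hydroxyl, or twice, and the triphenol may oxidise in air under base. Fallback, setting out from 3 (with 8 and 4) and returning at 9, with the order of the two alkylations inverted: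
   - The same CuCl2·2H2O/DBU/MeCN conditions at 0 °C are applied to 3, whose para hydroxyl is unhindered. This should give 1-[2,6-dihydroxy-4-(2-methylbut-3-yn-2-yloxy)phenyl]-2-methylpropan-1-one F3.
   - Twofold C-prenylation with 4 in 10% aq. KOH at 0 °C should pass through the monoprenyl ether 1-[2,6-dihydroxy-4-(2-methylbut-3-yn-2-yloxy)-3-(3-methylbut-2-enyl)phenyl]-2-methylpropan-1-one F4 (not isolated) and fill both free ring carbons to give 9.
   - This sequence bypasses the air-sensitive triphenol 6.

3. Step 2. The phenolate may be alkylated again at an already prenylated carbon or at oxygen, the second alkylation may stall, and the product may degrade oxidatively in base. Fallback, setting out from 3 and returning at 6: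
   - Friedel–Crafts prenylation of the neutral phenol with 2-methylbut-3-en-2-ol (2.2 equiv) and BF3·OEt2 (0.5 equiv) in dioxane at room temperature proceeds through the prenyl cation. Without a phenolate it cannot give geminal dialkylation.
   - It passes through 5, and a short reaction time limits acid-promoted chroman formation.
   - It makes no compound outside the list (entry F0 below).

## Further compounds

F1 | step 5 | racemic 3,5-dihydroxy-4,6-bis(3-methylbut-2-enyl)-6-(3-methylbuta-1,2-dienyl)-2-(2-methylpropanoyl)cyclohexa-2,4-dien-1-one | CC(C)=CCC1=C(O)C(CC=C(C)C)(C=C=C(C)C)C(=O)C(C(=O)C(C)C)=C1O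
F2 | step 5 | racemic 7-hydroxy-2,2-dimethyl-4a,8-bis(3-methylbut-2-enyl)-6-(2-methylpropanoyl)-2H-chromen-5(4aH)-one | CC(C)=CCC1=C2OC(C)(C)C=CC2(CC=C(C)C)C(=O)C(C(=O)C(C)C)=C1O
F3 | step 4 | 1-[2,6-dihydroxy-4-(2-methylbut-3-yn-2-yloxy)phenyl]-2-methylpropan-1-one | CC(C)C(=O)c1c(O)cc(OC(C)(C)C#C)cc1O
F4 | step 4 | 1-[2,6-dihydroxy-4-(2-methylbut-3-yn-2-yloxy)-3-(3-methylbut-2-enyl)phenyl]-2-methylpropan-1-one | CC(C)=CCc1c(O)c(C(=O)C(C)C)c(O)cc1OC(C)(C)C#C
F0 | step 2 | none | none
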